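Ring A is built from acyclic pieces instead of being carved out of a resorcinol. Cutting C1'–C2' and C5'–C6' leaves a four-carbon, oxygen-rich diene (C2'–C5') and a two-carbon ynone that already bears the 3-phenylpropanoyl chain. The feature used is the contiguous C1'(acyl)–C2'(OMe)–C3'(CH2Ar)–C4'(OH) array of ring A: one [4+2] addition and loss of methanol installs all four groups, with the C2' and C4' oxygens born differentiated as methyl ether and phenol. The diene is a 2-benzylated 1,1-dimethoxy-3-silyloxybutadiene carrying the ring-C phenol as a benzyl ether, made from an ortho ester via its ketene acetal. Hydrogenolysis finishes the synthesis.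

Key step: step 8

Assumption: 2-(benzyloxy)benzyl bromide 1 is taken as a catalogue compound. The ketene dimethyl acetal is reached through the trimethyl ortho ester (nitrile, Pinner reaction, elimination) because O-methylation of a methyl ester or its enolate does not dependably give ketene acetals. In 19 the methoxy group comes from the acetal carbon (ortho to the ketone) and the hydroxyl from the silyloxy carbon (para), as the target requires.

Step 1
Reactants: 1 2-(benzyloxy)benzyl bromide; 2 acetonitrile
Product: 4 3-[2-(benzyloxy)phenyl]propanenitrile, via (cyanomethyl)lithium 3 (not isolated)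
Conditions: 2 (3 equiv), n-BuLi (3 equiv), THF, −78 °C; then 1, −78 °C → rt
Reagents that add atoms: none
Why: SN2 alkylation of lithiated acetonitrile by a reactive benzylic bromide is a standard two-carbon nitrile homologation, and the excess of carbanion 3 holds back dialkylation.

Step 2
Reactants: 4 3-[2-(benzyloxy)phenyl]propanenitrile
Product: 6 1-(benzyloxy)-2-(3,3,3-trimethoxypropyl)benzene, via imidate hydrochloride 5 (not isolated)
Conditions: HCl (g), MeOH (1.1 equiv), Et2O, 0 °C; volatiles off; then MeOH (excess), hexane, rt, 3 d
Reagents that add atoms: methanol, CO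
Why: Pinner reaction: dry HCl adds methanol to the nitrile to give the imidate hydrochloride, whose alcoholysis in excess methanol should give the trimethyl ortho ester with precipitation of NH4Cl, under anhydrous acid that an aryl benzyl ether withstands.

Step 3
Reactants: 6 1-(benzyloxy)-2-(3,3,3-trimethoxypropyl)benzene
Product: 7 1-(benzyloxy)-2-(3,3-dimethoxyprop-2-en-1-yl)benzene
Conditions: Me3SiOTf (1.1 equiv), i-Pr2NEt (1.3 equiv), CH2Cl2, −20 °C → rt; pentane, filtration
Reagents that add atoms: none
Why: Lewis-acid-mediated β-elimination of methanol from an ortho ester: Me3SiOTf ionises 6 to a dimethoxycarbenium ion, which the hindered amine deprotonates at the α-CH2 to give the ketene acetal, the same reagent pair that converts acetals into enol ethers.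

Step 4
Reactants: 7 1-(benzyloxy)-2-(3,3-dimethoxyprop-2-en-1-yl)benzene; 8 acetyl chloride
Product: 9 3-[2-(benzyloxy)benzyl]-4,4-dimethoxybut-3-en-2-one
Conditions: Et3N (1.5 equiv), Et2O, −20 → 0 °C; purification on Et3N-deactivated silica
Reagents that add atoms: none
Why: C-Acylation of a ketene acetal with an acid chloride: the electron-rich β-carbon of 7 attacks acetyl chloride and the dimethoxycarbenium intermediate loses its acidic α-proton to Et3N, which should give the push–pull acylketene acetal.

Step 5
Reactants: 9 3-[2-(benzyloxy)benzyl]-4,4-dimethoxybut-3-en-2-one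
Product: 11 2-[2-(benzyloxy)benzyl]-1,1-dimethoxy-3-(trimethylsilyloxy)buta-1,3-diene, via lithium dienolate 10 (not isolated)
Conditions: LiN(i-Pr)2 (1.1 equiv), THF, −78 °C; Me3SiCl, −78 → 0 °C; pentane, filtration; used crude
Reagents that add atoms: chlorotrimethylsilane, C[Si](C)(C)Cl
Why: Kinetic enolisation at the only α-CH3 with LiN(i-Pr)2 followed by O-silylation is the usual way from 4,4-dialkoxybut-3-en-2-ones to 1,1-dialkoxy-3-silyloxybuta-1,3-dienes (silyl dienol ether formation).

Step 6
Reactants: 12 3-phenylpropanal; 13 ethynylmagnesium bromide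
Product: 15 (±)-5-phenylpent-1-yn-3-ol, via bromomagnesium alkoxide 14 (not isolated)
Conditions: THF, 0 °C; then cold 1 M HCl
Reagents that add atoms: none
Why: Grignard 1,2-addition of an alkynylmagnesium halide to an aliphatic aldehyde; the new carbinol centre forms as a racemate and is removed by the next oxidation.

Step 7
Reactants: 15 (±)-5-phenylpent-1-yn-3-ol
Product: 16 5-phenylpent-1-yn-3-one
Conditions: Dess–Martin periodinane, CH2Cl2, 0 °C → rt; used promptly
Reagents that add atoms: none
Why: Dess–Martin oxidation converts the secondary propargylic alcohol into the ynone under neutral, anhydrous conditions that spare the base- and nucleophile-sensitive terminal alkynyl ketone.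

Step 8
Reactants: 11 2-[2-(benzyloxy)benzyl]-1,1-dimethoxy-3-(trimethylsilyloxy)buta-1,3-diene; 16 5-phenylpent-1-yn-3-one
Product: 19 1-{3-[2-(benzyloxy)benzyl]-4-hydroxy-2-methoxyphenyl}-3-phenylpropan-1-one, via cyclohexadiene ketal adduct 17 (not isolated), via aryl silyl ether 18 (not isolated)
Conditions: 11 (1.5 equiv), toluene, rt → 70 °C; then 1 M HCl, THF, rt
Reagents that add atoms: none
Why: The electron-rich diene adds to the electron-poor ynone in a strongly asynchronous, normal-electron-demand [4+2] cycloaddition, in which bonding of the diene CH2 terminus (C5') to the ynone β-carbon (C6') runs ahead of bonding of the acetal carbon (C2') to the acyl-bearing carbon (C1'). The closest known reaction type is the Diels–Alder/aromatisation of 1,1-dimethoxy-3-silyloxybuta-1,3-dienes with propiolates and alkynyl ketones, which gives 4-hydroxy-2-methoxyaryl carbonyl compounds. Ring A is closed as a six-membered carbocycle by suprafacial [4π+2π] union of the s-cis diene with one π bond of the alkyne, both σ bonds (C1'–C2' and C5'–C6') arising in this one event; the 1,4-cyclohexadiene ketal 17 then aromatises by 1,4-elimination of methanol and dilute acid cleaves the aryl silyl ether 18. No stereocentre survives, so only regiochemistry has to be controlled: the largest HOMO coefficient sits on the unsubstituted CH2 terminus (fed by the C3 silyloxy group and, vinylogously, by the C1 methoxy groups) and the largest LUMO coefficient on the ynone β-carbon, which places the retained methoxy group ortho and the hydroxyl para to the ketone. Excess diene and exclusion of acid until the cycloaddition is complete should guard against protodesilylation of 11 and oligomerisation of 16.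

Step 9
Reactants: 19 1-{3-[2-(benzyloxy)benzyl]-4-hydroxy-2-methoxyphenyl}-3-phenylpropan-1-one
Product: 20 1-[4-hydroxy-3-(2-hydroxybenzyl)-2-methoxyphenyl]-3-phenylpropan-1-one
Conditions: H2 (1 atm), 10% Pd/C, EtOAc, rt
Reagents that add atoms: none
Why: Catalytic hydrogenolysis of the aryl benzyl ether over Pd/C at 1 atm is faster than reduction of the electron-rich para-hydroxy aryl ketone, and the diarylmethane C–C bond is not cleaved, so stopping after one equivalent of H2 should give the target.

Compound list
1 | 2-(benzyloxy)benzyl bromide | BrCc1ccccc1OCc1ccccc1 | starting material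
2 | acetonitrile | CC#N | starting material
3 | (cyanomethyl)lithium | [Li]CC#N | intermediate
4 | 3-[2-(benzyloxy)phenyl]propanenitrile | N#CCCc1ccccc1OCc1ccccc1 | intermediate
5 | methyl 3-[2-(benzyloxy)phenyl]propanimidate hydrochloride | COC(=N)CCc1ccccc1OCc1ccccc1.Cl | intermediate
6 | 1-(benzyloxy)-2-(3,3,3-trimethoxypropyl)benzene (trimethyl ortho ester) | COC(OC)(OC)CCc1ccccc1OCc1ccccc1 | intermediate
7 | 1-(benzyloxy)-2-(3,3-dimethoxyprop-2-en-1-yl)benzene (ketene dimethyl acetal) | COC(OC)=CCc1ccccc1OCc1ccccc1 | intermediate
8 | acetyl chloride | CC(Cl)=O | starting material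
9 | 3-[2-(benzyloxy)benzyl]-4,4-dimethoxybut-3-en-2-one | COC(OC)=C(Cc1ccccc1OCc1ccccc1)C(C)=O | intermediate
10 | lithium 3-[2-(benzyloxy)benzyl]-4,4-dimethoxybuta-1,3-dien-2-olate | [Li]OC(=C)C(Cc1ccccc1OCc1ccccc1)=C(OC)OC | intermediate
11 | 2-[2-(benzyloxy)benzyl]-1,1-dimethoxy-3-(trimethylsilyloxy)buta-1,3-diene | COC(OC)=C(Cc1ccccc1OCc1ccccc1)C(=C)O[Si](C)(C)C | intermediate
12 | 3-phenylpropanal | O=CCCc1ccccc1 | starting material
13 | ethynylmagnesium bromide | C#C[Mg]Br | starting material
14 | bromomagnesium 5-phenylpent-1-yn-3-olate (racemic) | C#CC(CCc1ccccc1)O[Mg]Br | intermediate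
15 | (±)-5-phenylpent-1-yn-3-ol | C#CC(O)CCc1ccccc1 | intermediate
16 | 5-phenylpent-1-yn-3-one | C#CC(=O)CCc1ccccc1 | intermediate
17 | 1-{5-[2-(benzyloxy)benzyl]-6,6-dimethoxy-4-(trimethylsilyloxy)cyclohexa-1,4-dien-1-yl}-3-phenylpropan-1-one | COC1(OC)C(C(=O)CCc2ccccc2)=CCC(O[Si](C)(C)C)=C1Cc1ccccc1OCc1ccccc1 | intermediate
18 | 1-{3-[2-(benzyloxy)benzyl]-2-methoxy-4-(trimethylsilyloxy)phenyl}-3-phenylpropan-1-one | COc1c(C(=O)CCc2ccccc2)ccc(O[Si](C)(C)C)c1Cc1ccccc1OCc1ccccc1 | intermediate
19 | 1-{3-[2-(benzyloxy)benzyl]-4-hydroxy-2-methoxyphenyl}-3-phenylpropan-1-one (3'-(2-benzyloxybenzyl)-4'-hydroxy-2'-methoxydihydrochalcone) | COc1c(C(=O)CCc2ccccc2)ccc(O)c1Cc1ccccc1OCc1ccccc1 | intermediate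
20 | 1-[4-hydroxy-3-(2-hydroxybenzyl)-2-methoxyphenyl]-3-phenylpropan-1-one | COc1c(C(=O)CCc2ccccc2)ccc(O)c1Cc1ccccc1O | target

Total step count: 9 (five to the diene, two to the ynone, cycloaddition, hydrogenolysis).
Longest linear sequence: 7 (steps 1, 2, 3, 4, 5, 8, 9).

Steps most likely to fail

1. Step 8. The crowded, fully substituted acetal terminus may close slowly, so that the sequence stalls after the first C–C bond, while the diene is lost by protodesilylation and the ynone by oligomerisation. Fallback: setting out from diene 11 and ynone 16 and returning at 19, the ring is made in two polar stages instead of one pericyclic event. A TiCl4-mediated Mukaiyama–Michael addition (CH2Cl2, −78 °C) forms only C5'–C6' and, after aqueous work-up, should give the open-chain (5E)-2-[2-(benzyloxy)benzyl]-1,1-dimethoxy-9-phenylnona-1,5-diene-3,7-dione F1. NaOMe in MeOH then generates the extended enolate, whose carbon α to the phenethyl ketone adds to the ketene-acetal carbon and expels methoxide (intramolecular addition–elimination, six-membered closure). Tautomerisation of the resulting dienone should deliver 19.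

2. Step 4. The dimethoxycarbenium chloride ion pair may collapse by O-demethylation to the β-keto ester faster than it loses its α-proton, and acetyl chloride may be diverted to ketene, which adds [2+2] to the ketene acetal. Fallback: setting out from bromide 1 and acetyl chloride 8 and returning at 9, the benzyl group is attached last by cross-coupling instead of acylating a preformed ketene acetal. AlCl3-mediated acylation of commercial 1,1-dichloroethene with 8, with loss of HCl, should give 4,4-dichlorobut-3-en-2-one F2. NaOMe in MeOH exchanges both chlorides to give 4,4-dimethoxybut-3-en-2-one F3. N-Bromosuccinimide (CH2Cl2, 0 °C) brominates the nucleophilic C3 to give 3-bromo-4,4-dimethoxybut-3-en-2-one F4. Zinc insertion into 1 (Zn dust, LiCl, THF) gives [2-(benzyloxy)benzyl]zinc bromide F5, and Negishi coupling of F4 with F5 (Pd(OAc)2, SPhos, THF, rt) should give 9.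

3. Step 2. During the slow alcoholysis the imidate hydrochloride may be demethylated by chloride to the primary amide, or hydrolysed by adventitious water to the methyl ester, before the ortho ester forms. Fallback: setting out from nitrile 4 and returning at 6, the imidate is made by O-alkylation of an amide with a non-nucleophilic counter-ion. Hydration of 4 (H2O2, K2CO3, DMSO) should give 3-[2-(benzyloxy)phenyl]propanamide F6. O-Methylation with Me3OBF4 (CH2Cl2, rt) gives methyl 3-[2-(benzyloxy)phenyl]propanimidate tetrafluoroborate F7, and methanolysis of this salt (MeOH, rt) should give 6.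

Further compounds
F1 | step 8 | (5E)-2-[2-(benzyloxy)benzyl]-1,1-dimethoxy-9-phenylnona-1,5-diene-3,7-dione | COC(OC)=C(Cc1ccccc1OCc1ccccc1)C(=O)C/C=C/C(=O)CCc1ccccc1
F2 | step 4 | 4,4-dichlorobut-3-en-2-one | CC(=O)C=C(Cl)Cl
F3 | step 4 | 4,4-dimethoxybut-3-en-2-one | COC(OC)=CC(C)=O
F4 | step 4 | 3-bromo-4,4-dimethoxybut-3-en-2-one | COC(OC)=C(Br)C(C)=O
F5 | step 4 | [2-(benzyloxy)benzyl]zinc bromide | Br[Zn]Cc1ccccc1OCc1ccccc1
F6 | step 2 | 3-[2-(benzyloxy)phenyl]propanamide | NC(=O)CCc1ccccc1OCc1ccccc1
F7 | step 2 | methyl 3-[2-(benzyloxy)phenyl]propanimidate tetrafluoroborate | COC(=[NH2+])CCc1ccccc1OCc1ccccc1.F[B-](F)(F)F
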